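**Retrosynthetic overview**
- The target is cut at the bond between the ketone carbon and the α-carbon of the enone, giving a fully functionalised, unprotected ring-A salicylaldehyde and 4-ethynylphenol; the two are joined in the last step by Rh-catalysed alkyne hydroacylation.
- Enabling feature: the free O2'–H on ring A, ortho to C1' that carries the acyl carbon. O2' and the acyl carbon hold rhodium in a five-membered chelate (Rh, O2', C2', C1', acyl C).
- The aldehyde comes from ortho-formylation of a mirror-symmetric 2-alkenyl-5-methoxyresorcinol, whose two free ring positions are equivalent.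
- The Z-alkene and the tertiary alcohol come from a temporary lactone ring: 5-hydroxy-7-methoxycoumarin is opened with two equivalents of MeLi, so its endocyclic cis C3=C4 bond becomes the Z-alkene.
- Rings: none is built. Both benzene rings are bought, and the only ring event is the opening of the coumarin pyranone ring in step 2.

Key step: step 4

Remark: the target has no stereocentre, so "single isomer" is taken to mean the Z side-chain alkene and the E enone. Ring A locants: C1' bears the C=O, C2' OH, C3' the side chain, C4' OH, C6' OMe.

**Step 1**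
Reactants: 1 5,7-dihydroxycoumarin
Product: 2 5-hydroxy-7-methoxycoumarin
Conditions: MeI (1.05 equiv), K2CO3 (1.0 equiv), acetone, rt
Reagents that add atoms: iodomethane, CI
Why: Williamson O-methylation with one equivalent of base and electrophile should go at O7, the more acidic and less hindered phenol of a 5,7-dihydroxycoumarin (the 5-OH is peri to C4–H), which fixes the future C6' methoxy group before the ring is opened.

**Step 2**
Reactants: 2 5-hydroxy-7-methoxycoumarin
Product: 4 2-[(Z)-3-hydroxy-3-methylbut-1-en-1-yl]-5-methoxybenzene-1,3-diol, via ring-opened Z-methyl ketone 3 (not isolated)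
Conditions: MeLi (4.5 equiv), THF, −78 → 0 °C; sat. aq. NH4Cl, 0 °C; Et3N-deactivated silica
Reagents that add atoms: methyllithium, [Li]C
Why: Double 1,2-addition of an organolithium to a lactone (the classical coumarin to cis-2-hydroxycinnamyl carbinol ring-opening) after deprotonation of the 5-OH: the first addition opens the pyranone to ketone 3, which is more electrophilic than the lactone and is trapped at once, so the cis C3=C4 bond of the coumarin is carried over as the Z-alkene and the lactone oxygen becomes the second flanking phenol.

**Step 3**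
Reactants: 4 2-[(Z)-3-hydroxy-3-methylbut-1-en-1-yl]-5-methoxybenzene-1,3-diol
Product: 6 2,4-dihydroxy-3-[(Z)-3-hydroxy-3-methylbut-1-en-1-yl]-6-methoxybenzaldehyde, via benzylic alcohol 5 (not isolated)
Conditions: MgCl2 (2.5 equiv), Et3N (5 equiv), (CH2O)n (2.5 equiv), THF, 60 °C; aq. NH4Cl work-up
Reagents that add atoms: paraformaldehyde (reacts as formaldehyde), C=O
Why: Magnesium-mediated ortho-formylation of a phenol (Casnati–Skattebøl): the Mg phenoxide delivers formaldehyde to the ortho carbon and the benzylic alkoxide of 5 is oxidised by hydride transfer to a second formaldehyde, all under basic conditions that should spare the acid-labile Z-allylic tertiary alcohol; the two free ring positions of 4 are related by its mirror plane, so only one regioisomer can form, and the first formyl group deactivates the ring towards a second.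

**Step 4**
Reactants: 6 2,4-dihydroxy-3-[(Z)-3-hydroxy-3-methylbut-1-en-1-yl]-6-methoxybenzaldehyde; 7 4-ethynylphenol
Product: 8 target
Conditions: [RhCl(cod)]2 (2.5 mol %), dppf (5 mol %), Na2CO3 (10 mol %), 7 (1.5 equiv), degassed toluene/1,4-dioxane, 80 °C
Reagents that add atoms: none
Why: Rh(I)-catalysed chelation-assisted alkyne hydroacylation: the rhodium phenoxide formed at O2' with catalytic Na2CO3 inserts into the formyl C–H bond to give a five-membered acyl-rhodium(III) hydride chelate (Rh, O2', C2', C1', acyl C), which is held against decarbonylation. Coordination of the terminal alkyne of 7, syn-hydrometalation that places Rh on the unsubstituted terminal carbon, and C–C reductive elimination should then form the acyl–Cα bond and release the catalyst. The closest known reaction type is the Rh/diphosphine-catalysed intermolecular coupling of salicylaldehydes with alkynes to give 2-alkenoylphenols. No ring is closed and no stereocentre is formed; the E geometry of the new enone follows from the syn addition of the acyl group and hydrogen across the triple bond. The step needs linear over branched regioselectivity, which the terminal alkyne should secure because its aryl-bearing carbon is the hindered site for Rh–C bond formation under the wide-bite-angle ligand. It also needs chemoselectivity for the formyl C–H bond, which the ortho O2'–H secures as the only chelating group, while the 1,2-disubstituted Z side-chain alkene inserts far more slowly than the alkyne and cannot reach the acyl carbon without bridging meta positions.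

**Compound list**
1 | 5,7-dihydroxycoumarin (5,7-dihydroxy-2H-chromen-2-one) | O=C1C=Cc2c(O)cc(O)cc2O1 | starting material
2 | 5-hydroxy-7-methoxycoumarin (5-hydroxy-7-methoxy-2H-chromen-2-one) | O=C1C=Cc2c(O)cc(OC)cc2O1 | intermediate
3 | (Z)-4-(2,6-dihydroxy-4-methoxyphenyl)but-3-en-2-one, present as its lithium phenoxide | COc1cc(O)c(/C=C\C(C)=O)c(O)c1 | intermediate (not isolated)
4 | 2-[(Z)-3-hydroxy-3-methylbut-1-en-1-yl]-5-methoxybenzene-1,3-diol | COc1cc(O)c(/C=C\C(C)(C)O)c(O)c1 | intermediate
5 | 4-(hydroxymethyl)-2-[(Z)-3-hydroxy-3-methylbut-1-en-1-yl]-5-methoxybenzene-1,3-diol, present as its magnesium alkoxide | COc1cc(O)c(/C=C\C(C)(C)O)c(O)c1CO | intermediate (not isolated)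
6 | 2,4-dihydroxy-3-[(Z)-3-hydroxy-3-methylbut-1-en-1-yl]-6-methoxybenzaldehyde | COc1cc(O)c(/C=C\C(C)(C)O)c(O)c1C=O | intermediate
7 | 4-ethynylphenol | C#Cc1ccc(O)cc1 | starting material
8 | (E)-1-{2,4-dihydroxy-3-[(Z)-3-hydroxy-3-methylbut-1-en-1-yl]-6-methoxyphenyl}-3-(4-hydroxyphenyl)prop-2-en-1-one | COc1cc(O)c(/C=C\C(C)(C)O)c(O)c1C(=O)/C=C/c1ccc(O)cc1 | target

**Step count and risks**
Total step count: 4. Longest linear sequence: 4 steps (1 → 2 → 4 → 6 → 8); 7 is bought.

Steps most likely to fail, riskiest first:

1. Step 4. What may go wrong: loss of regiocontrol in the hydrometalation (branched 1,1-disubstituted enone), Rh–H-mediated Z-to-E isomerisation of the side-chain alkene, decarbonylation of the acyl-rhodium species, oligomerisation of the alkyne, or base-induced oxa-Michael closure of the product to the flavanone. Fallback (from 6, back at 8): the same bond is made by stoichiometric acetylide addition instead of C–H activation. Aldehyde 6 is deprotonated at its three OH groups (LiHMDS, 3 equiv, THF, −78 °C) and treated with the dilithio derivative of 7 (7, n-BuLi 2 equiv). After NH4Cl work-up this should give the racemic propargylic alcohol 4-[1-hydroxy-3-(4-hydroxyphenyl)prop-2-yn-1-yl]-2-[(Z)-3-hydroxy-3-methylbut-1-en-1-yl]-5-methoxybenzene-1,3-diol F1. Base-mediated redox isomerisation of F1 (KOtBu in excess over the phenols, DMSO, rt; propargyl–allenyl prototropy, then tautomerisation) should then give the E-enone 8.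

2. Step 3. What may go wrong: over-formylation and phenol–formaldehyde oligomerisation of the very electron-rich resorcinol, or Mg(II)- and heat-promoted dehydrative cyclisation of the Z-allylic alcohol onto a flanking phenol (2,2-dimethylchromene formation). Fallback (from 2, back at 6): the formyl group is introduced on the robust coumarin and carried through the organolithium step as an aminal. Duff formylation of 2 (hexamethylenetetramine, TFA, 80 °C, then water) should give 5-hydroxy-7-methoxy-2-oxo-2H-chromene-6-carbaldehyde F2, ortho to the free 5-OH. Condensation with N,N'-dimethylethane-1,2-diamine (toluene, 4 Å MS, rt) should give 6-(1,3-dimethylimidazolidin-2-yl)-5-hydroxy-7-methoxy-2H-chromen-2-one F3. MeLi (4.5 equiv, THF, −78 → 0 °C) should open the lactone through the ring-opened methyl ketone (Z)-4-[3-(1,3-dimethylimidazolidin-2-yl)-2,6-dihydroxy-4-methoxyphenyl]but-3-en-2-one F4 (not isolated) to 4-(1,3-dimethylimidazolidin-2-yl)-2-[(Z)-3-hydroxy-3-methylbut-1-en-1-yl]-5-methoxybenzene-1,3-diol F5. Hydrolysis of the aminal in aq. NH4Cl/THF or on moist silica should return aldehyde 6.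

3. Step 2. What may go wrong: the lithium 5-phenoxide is a vinylogous carboxylate that deactivates the lactone, so the second addition may stall and conjugate addition at C4 may compete; the product may also cyclise with loss of water on work-up. Fallback (from 2, back at 4): the phenol is masked so that the lactone reacts as an ordinary ester at low temperature. Silylation of 2 (TIPSCl, imidazole, DMF, rt) should give 7-methoxy-5-[(triisopropylsilyl)oxy]-2H-chromen-2-one F6. MeLi (2.5 equiv, THF, −78 °C) should then give, through (Z)-4-{2-hydroxy-4-methoxy-6-[(triisopropylsilyl)oxy]phenyl}but-3-en-2-one F7 (not isolated), 2-[(Z)-3-hydroxy-3-methylbut-1-en-1-yl]-5-methoxy-3-[(triisopropylsilyl)oxy]phenol F8. Desilylation (TBAF, THF, 0 °C) should return triol 4.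

**Further compounds**
F1 | step 4 | 4-[1-hydroxy-3-(4-hydroxyphenyl)prop-2-yn-1-yl]-2-[(Z)-3-hydroxy-3-methylbut-1-en-1-yl]-5-methoxybenzene-1,3-diol (racemic) | COc1cc(O)c(/C=C\C(C)(C)O)c(O)c1C(O)C#Cc1ccc(O)cc1
F2 | step 3 | 5-hydroxy-7-methoxy-2-oxo-2H-chromene-6-carbaldehyde | O=C1C=Cc2c(O)c(C=O)c(OC)cc2O1
F3 | step 3 | 6-(1,3-dimethylimidazolidin-2-yl)-5-hydroxy-7-methoxy-2H-chromen-2-one | O=C1C=Cc2c(O)c(C3N(C)CCN3C)c(OC)cc2O1
F4 | step 3 | (Z)-4-[3-(1,3-dimethylimidazolidin-2-yl)-2,6-dihydroxy-4-methoxyphenyl]but-3-en-2-one | COc1cc(O)c(/C=C\C(C)=O)c(O)c1C1N(C)CCN1C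
F5 | step 3 | 4-(1,3-dimethylimidazolidin-2-yl)-2-[(Z)-3-hydroxy-3-methylbut-1-en-1-yl]-5-methoxybenzene-1,3-diol | COc1cc(O)c(/C=C\C(C)(C)O)c(O)c1C1N(C)CCN1C
F6 | step 2 | 7-methoxy-5-[(triisopropylsilyl)oxy]-2H-chromen-2-one | O=C1C=Cc2c(O[Si](C(C)C)(C(C)C)C(C)C)cc(OC)cc2O1
F7 | step 2 | (Z)-4-{2-hydroxy-4-methoxy-6-[(triisopropylsilyl)oxy]phenyl}but-3-en-2-one | COc1cc(O)c(/C=C\C(C)=O)c(O[Si](C(C)C)(C(C)C)C(C)C)c1
F8 | step 2 | 2-[(Z)-3-hydroxy-3-methylbut-1-en-1-yl]-5-methoxy-3-[(triisopropylsilyl)oxy]phenol | COc1cc(O)c(/C=C\C(C)(C)O)c(O[Si](C(C)C)(C(C)C)C(C)C)c1
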